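**Retrosynthetic overview**

1. The target is a depside. The last steps only unmask it: hydrogenolysis of the ring B benzyl ester, BCl3 cleavage of the two ethers that sit ortho to carbonyl groups, and before that a Fukuyama coupling that turns a CH2–C(=O)SEt arm into the 2-oxopentyl ketone.
2. The strategy rests on ring A: the depside carbonyl on C1 and the CH2–C(=O) arm on C6 are on adjacent carbons, and the C2 oxygen flanks the acyl carbon. This is the ortho acyl/alkyl pattern, acyl next to oxygen, that insertion of a 3-alkoxybenzyne into a C–C bond of a 1,3-dicarbonyl compound produces.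
3. Key disconnection: both C1–C(=O) and C6–CH2 of ring A are cut. This gives 3,5-dimethoxybenzyne (from its ortho-silyl triflate) and a mixed malonate tBuO2C–CH2–CO2–(ring B aryl) that already holds the depside C–O bond.
4. The silyl triflate comes from 3,5-dimethoxyphenol (bromination, silylation, retro-Brook shift and triflation). The malonate comes from 5-propylresorcinol (carboxylation, benzyl ester, temporary 4'-O-silyl group, 2'-O-benzylation, desilylation, malonylation).
5. No ring is formed in the route: both benzene rings are bought, ring B is dressed first, and ring A receives its two carbon substituents in the key step.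

Key step: step 10

Remark: the target has no stereocentre, so no step has to control configuration. Ring A is numbered from the carbon bearing the depside carbonyl (C1; OH on C2, OMe on C4, 2-oxopentyl on C6) and ring B from the carbon bearing CO2H (C1'; OH on C2', depside oxygen on C4', propyl on C6').

**Route**

Step 1
Reactants: 1 3,5-dimethoxyphenol
Product: 2 2-bromo-3,5-dimethoxyphenol
Conditions: NBS (1.0 equiv), CH2Cl2, −78 °C → rt
Reagents that add atoms: N-bromosuccinimide, O=C1CCC(=O)N1Br
Why: Electrophilic aromatic bromination of the highly activated phenol should favour the position ortho to the hydroxyl group (C2) over C4 between the two methoxy groups at low temperature in a non-polar solvent, and the minor isomer is separable by chromatography.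

Step 2
Reactants: 2 2-bromo-3,5-dimethoxyphenol
Product: 3 (2-bromo-3,5-dimethoxyphenoxy)trimethylsilane
Conditions: (Me3Si)2NH, THF, 70 °C; concentrate
Reagents that add atoms: hexamethyldisilazane, C[Si](C)(C)N[Si](C)(C)C
Why: O-Silylation of the phenol with hexamethyldisilazane needs no base and leaves only ammonia, so the silyl ether can be used after evaporation.

Step 3
Reactants: 3 (2-bromo-3,5-dimethoxyphenoxy)trimethylsilane
Product: 6 3,5-dimethoxy-2-(trimethylsilyl)phenyl trifluoromethanesulfonate, via aryllithium 4 (not isolated), via lithium 2-silylphenoxide 5 (not isolated)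
Conditions: n-BuLi, THF, −100 → −80 °C; then Tf2O, −100 °C → rt
Reagents that add atoms: trifluoromethanesulfonic anhydride, O=S(=O)(OS(=O)(=O)C(F)(F)F)C(F)(F)F
Why: Bromine–lithium exchange gives aryllithium 4, the ortho silyloxy group passes its silyl group to carbon in a retro-Brook 1,3-shift to give phenoxide 5, and Tf2O traps the oxygen, which is the standard way to ortho-silylaryl triflates.

Step 4
Reactants: 7 5-propylresorcinol
Product: 8 2,4-dihydroxy-6-propylbenzoic acid
Conditions: MeOMgOCO2Me (2 M in DMF), 120 °C; then cold aq HCl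
Reagents that add atoms: methoxymagnesium methyl carbonate, COC(=O)O[Mg]OC
Why: Kolbe–Schmitt-type ortho-carboxylation of the resorcinol by the magnesium carbonate reagent, a method used for 5-alkylresorcinols, should place CO2H at C4 (ortho to one hydroxyl, para to the other), and cold acidic work-up avoids decarboxylation.

Step 5
Reactants: 8 2,4-dihydroxy-6-propylbenzoic acid
Product: 9 benzyl 2,4-dihydroxy-6-propylbenzoate
Conditions: BnBr (1.05 equiv), KHCO3, DMF, rt
Reagents that add atoms: benzyl bromide, BrCc1ccccc1
Why: SN2 alkylation of the carboxylate, the only group that bicarbonate deprotonates, should leave both phenols free.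

Step 6
Reactants: 9 benzyl 2,4-dihydroxy-6-propylbenzoate
Product: 10 benzyl 4-[(tert-butyldimethylsilyl)oxy]-2-hydroxy-6-propylbenzoate
Conditions: TBSCl (1.05 equiv), imidazole, CH2Cl2, 0 °C
Reagents that add atoms: tert-butyldimethylsilyl chloride, CC(C)(C)[Si](C)(C)Cl
Why: Selective silylation of the 4'-hydroxyl is expected because the 2'-hydroxyl is hydrogen-bonded to the ester carbonyl and far less nucleophilic.

Step 7
Reactants: 10 benzyl 4-[(tert-butyldimethylsilyl)oxy]-2-hydroxy-6-propylbenzoate
Product: 11 benzyl 2-(benzyloxy)-4-[(tert-butyldimethylsilyl)oxy]-6-propylbenzoate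
Conditions: BnOH, PPh3, DIAD, THF, 0 °C → rt
Reagents that add atoms: benzyl alcohol, OCc1ccccc1
Why: Mitsunobu etherification benzylates the remaining hydrogen-bonded phenol under neutral conditions, which avoids the silyl loss or migration that a carbonate-base alkylation could cause.

Step 8
Reactants: 11 benzyl 2-(benzyloxy)-4-[(tert-butyldimethylsilyl)oxy]-6-propylbenzoate
Product: 12 benzyl 2-(benzyloxy)-4-hydroxy-6-propylbenzoate
Conditions: Bu4NF, AcOH, THF, 0 °C
Reagents that add atoms: none
Why: Fluoride cleavage of the aryl silyl ether, buffered with acetic acid, frees the 4'-phenol without touching the benzyl ether or benzyl ester.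

Step 9
Reactants: 12 benzyl 2-(benzyloxy)-4-hydroxy-6-propylbenzoate; 13 mono-tert-butyl malonate
Product: 14 3-(benzyloxy)-4-[(benzyloxy)carbonyl]-5-propylphenyl tert-butyl malonate
Conditions: DCC, DMAP (cat.), CH2Cl2, 0 °C → rt
Reagents that add atoms: none
Why: Steglich esterification of the phenol with the malonic half-ester is reliable, helped by the ease with which malonic half-esters are activated by carbodiimides.

Step 10
Reactants: 6 3,5-dimethoxy-2-(trimethylsilyl)phenyl trifluoromethanesulfonate; 14 3-(benzyloxy)-4-[(benzyloxy)carbonyl]-5-propylphenyl tert-butyl malonate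
Product: 18 3-(benzyloxy)-4-[(benzyloxy)carbonyl]-5-propylphenyl 2-(2-tert-butoxy-2-oxoethyl)-4,6-dimethoxybenzoate, via 3,5-dimethoxybenzyne 15 (not isolated), via aryl cesium adduct 16 (not isolated), via benzocyclobutenoxide 17 (not isolated)
Conditions: CsF (2.5 equiv), MeCN, rt, 6 (1.2 equiv) added slowly
Reagents that add atoms: none
Why: Proposed new method: fluoride desilylates 6 to aryne 15 and deprotonates 14, and the malonate carbanion adds to the aryne carbon remote from the flanking methoxy group (the inductively favoured site), which places the aryl anion of 16 next to that methoxy group. This anion attacks the aryl ester carbonyl in a 4-exo-trig closure to the benzocyclobutenoxide 17, and strain-driven C–C cleavage then releases the benzylic tert-butyl ester enolate, which takes a proton from further 14 to give 18. The closest known reactions are the insertion of arynes into the C–C bond of dialkyl malonates and the acyl-alkylation of arynes with beta-keto esters; what is new is a mixed aryl/tert-butyl malonate in which only the aryloxycarbonyl group migrates. No lasting ring and no stereocentre is formed, since the four-membered ring and the two stereocentres of 17 vanish on ring opening. The step needs attack at the aryl ester and not the tert-butyl ester, secured by the higher electrophilicity of the aryl ester and the bulk of the tert-butyl group, and C–C cleavage of 17 rather than loss of the ring B phenoxide, secured by relief of cyclobutene strain and by the fact that re-addition of that phenoxide to the benzocyclobutenone would only regenerate 17. Slow addition of 6 at room temperature keeps the aryne concentration low, so that the product and any free phenoxide should not be arylated.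

Step 11
Reactants: 18 3-(benzyloxy)-4-[(benzyloxy)carbonyl]-5-propylphenyl 2-(2-tert-butoxy-2-oxoethyl)-4,6-dimethoxybenzoate
Product: 19 2-[2-({3-(benzyloxy)-4-[(benzyloxy)carbonyl]-5-propylphenoxy}carbonyl)-3,5-dimethoxyphenyl]acetic acid
Conditions: CF3CO2H, CH2Cl2, 0 °C → rt; evaporate, no basic work-up
Reagents that add atoms: none
Why: Acidolysis of the tert-butyl ester with loss of isobutene should spare the benzyl ester, the benzyl ether and the hindered diaryl ester, and the acid is kept away from base so that its carboxylate cannot attack the neighbouring aryl ester.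

Step 12
Reactants: 19 2-[2-({3-(benzyloxy)-4-[(benzyloxy)carbonyl]-5-propylphenoxy}carbonyl)-3,5-dimethoxyphenyl]acetic acid
Product: 20 3-(benzyloxy)-4-[(benzyloxy)carbonyl]-5-propylphenyl 2-[2-(ethylsulfanyl)-2-oxoethyl]-4,6-dimethoxybenzoate
Conditions: EtSH, DCC, DMAP (cat.), CH2Cl2, 0 °C
Reagents that add atoms: ethanethiol, CCS
Why: Steglich-type thioesterification of the unhindered arylacetic acid with the strongly nucleophilic thiol should proceed at low temperature without disturbing the depside ester.

Step 13
Reactants: 20 3-(benzyloxy)-4-[(benzyloxy)carbonyl]-5-propylphenyl 2-[2-(ethylsulfanyl)-2-oxoethyl]-4,6-dimethoxybenzoate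
Product: 21 3-(benzyloxy)-4-[(benzyloxy)carbonyl]-5-propylphenyl 2,4-dimethoxy-6-(2-oxopentyl)benzoate
Conditions: n-PrZnBr (0.5 M in THF, 2 equiv), PdCl2(PPh3)2 (cat.), toluene, rt
Reagents that add atoms: propylzinc bromide, CCC[Zn]Br
Why: In the Fukuyama coupling, zerovalent palladium formed from PdCl2(PPh3)2 inserts only into the C(acyl)–S bond, and transmetallation with the alkylzinc halide followed by reductive elimination gives the ketone, to which the organozinc does not add further.

Step 14
Reactants: 21 3-(benzyloxy)-4-[(benzyloxy)carbonyl]-5-propylphenyl 2,4-dimethoxy-6-(2-oxopentyl)benzoate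
Product: 22 benzyl 2-hydroxy-4-{[2-hydroxy-4-methoxy-6-(2-oxopentyl)benzoyl]oxy}-6-propylbenzoate
Conditions: BCl3 (1 M in CH2Cl2), C6HMe5, CH2Cl2, −78 → 0 °C; then MeOH, H2O, cold
Reagents that add atoms: none
Why: BCl3 held between a carbonyl oxygen and an ortho ether oxygen should cleave the C2 methyl ether of ring A and the C2' benzyl ether of ring B, with pentamethylbenzene taking up the benzyl cation, while the unchelated C4 methyl ether and, at this temperature, the benzyl ester are expected to remain.

Step 15
Reactants: 22 benzyl 2-hydroxy-4-{[2-hydroxy-4-methoxy-6-(2-oxopentyl)benzoyl]oxy}-6-propylbenzoate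
Product: 23 2-hydroxy-4-{[2-hydroxy-4-methoxy-6-(2-oxopentyl)benzoyl]oxy}-6-propylbenzoic acid (CNP0187582.0)
Conditions: H2 (1 atm), Pd/C, EtOAc, rt
Reagents that add atoms: none
Why: Hydrogenolysis of the benzyl ester over palladium on carbon is neutral and mild, so the aliphatic ketone, the depside ester and the easily decarboxylated salicylic acid should survive.

**Compound list**

1 | 3,5-dimethoxyphenol | COc1cc(O)cc(OC)c1 | starting material
2 | 2-bromo-3,5-dimethoxyphenol | COc1cc(O)c(Br)c(OC)c1 | intermediate
3 | (2-bromo-3,5-dimethoxyphenoxy)trimethylsilane | COc1cc(O[Si](C)(C)C)c(Br)c(OC)c1 | intermediate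
4 | [2,4-dimethoxy-6-(trimethylsilyloxy)phenyl]lithium | COc1cc(O[Si](C)(C)C)c([Li])c(OC)c1 | intermediate (not isolated)
5 | lithium 3,5-dimethoxy-2-(trimethylsilyl)phenoxide | COc1cc([O-])c([Si](C)(C)C)c(OC)c1.[Li+] | intermediate (not isolated)
6 | 3,5-dimethoxy-2-(trimethylsilyl)phenyl trifluoromethanesulfonate | COc1cc(OC)c([Si](C)(C)C)c(OS(=O)(=O)C(F)(F)F)c1 | intermediate
7 | 5-propylresorcinol | CCCc1cc(O)cc(O)c1 | starting material
8 | 2,4-dihydroxy-6-propylbenzoic acid | CCCc1cc(O)cc(O)c1C(=O)O | intermediate
9 | benzyl 2,4-dihydroxy-6-propylbenzoate | CCCc1cc(O)cc(O)c1C(=O)OCc1ccccc1 | intermediate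
10 | benzyl 4-[(tert-butyldimethylsilyl)oxy]-2-hydroxy-6-propylbenzoate | CCCc1cc(O[Si](C)(C)C(C)(C)C)cc(O)c1C(=O)OCc1ccccc1 | intermediate
11 | benzyl 2-(benzyloxy)-4-[(tert-butyldimethylsilyl)oxy]-6-propylbenzoate | CCCc1cc(O[Si](C)(C)C(C)(C)C)cc(OCc2ccccc2)c1C(=O)OCc1ccccc1 | intermediate
12 | benzyl 2-(benzyloxy)-4-hydroxy-6-propylbenzoate | CCCc1cc(O)cc(OCc2ccccc2)c1C(=O)OCc1ccccc1 | intermediate
13 | mono-tert-butyl malonate (3-tert-butoxy-3-oxopropanoic acid) | CC(C)(C)OC(=O)CC(=O)O | starting material
14 | 3-(benzyloxy)-4-[(benzyloxy)carbonyl]-5-propylphenyl tert-butyl malonate | CC(C)(C)OC(=O)CC(=O)Oc1cc(OCc2ccccc2)c(C(=O)OCc2ccccc2)c(CCC)c1 | intermediate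
15 | 3,5-dimethoxybenzyne (1,2-didehydro-3,5-dimethoxybenzene) | COC1=CC(OC)=CC#C1 | intermediate (not isolated)
16 | 3-(benzyloxy)-4-[(benzyloxy)carbonyl]-5-propylphenyl tert-butyl 2-(2-cesio-3,5-dimethoxyphenyl)malonate | COc1cc(OC)c([Cs])c(c1)C(C(=O)OC(C)(C)C)C(=O)Oc1cc(OCc2ccccc2)c(C(=O)OCc2ccccc2)c(CCC)c1 | intermediate (not isolated)
17 | cesium benzocyclobutenoxide formed by closure of 16 onto the aryl ester carbonyl (racemic, transient) | COc1cc(OC)c2c(c1)C(C(=O)OC(C)(C)C)C2([O-])Oc1cc(OCc3ccccc3)c(C(=O)OCc3ccccc3)c(CCC)c1.[Cs+] | intermediate (not isolated)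
18 | 3-(benzyloxy)-4-[(benzyloxy)carbonyl]-5-propylphenyl 2-(2-tert-butoxy-2-oxoethyl)-4,6-dimethoxybenzoate | COc1cc(OC)c(C(=O)Oc2cc(OCc3ccccc3)c(C(=O)OCc3ccccc3)c(CCC)c2)c(CC(=O)OC(C)(C)C)c1 | intermediate
19 | 2-[2-({3-(benzyloxy)-4-[(benzyloxy)carbonyl]-5-propylphenoxy}carbonyl)-3,5-dimethoxyphenyl]acetic acid | COc1cc(OC)c(C(=O)Oc2cc(OCc3ccccc3)c(C(=O)OCc3ccccc3)c(CCC)c2)c(CC(=O)O)c1 | intermediate
20 | 3-(benzyloxy)-4-[(benzyloxy)carbonyl]-5-propylphenyl 2-[2-(ethylsulfanyl)-2-oxoethyl]-4,6-dimethoxybenzoate | COc1cc(OC)c(C(=O)Oc2cc(OCc3ccccc3)c(C(=O)OCc3ccccc3)c(CCC)c2)c(CC(=O)SCC)c1 | intermediate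
21 | 3-(benzyloxy)-4-[(benzyloxy)carbonyl]-5-propylphenyl 2,4-dimethoxy-6-(2-oxopentyl)benzoate | COc1cc(OC)c(C(=O)Oc2cc(OCc3ccccc3)c(C(=O)OCc3ccccc3)c(CCC)c2)c(CC(=O)CCC)c1 | intermediate
22 | benzyl 2-hydroxy-4-{[2-hydroxy-4-methoxy-6-(2-oxopentyl)benzoyl]oxy}-6-propylbenzoate | CCCC(=O)Cc1cc(OC)cc(O)c1C(=O)Oc1cc(O)c(C(=O)OCc2ccccc2)c(CCC)c1 | intermediate
23 | 2-hydroxy-4-{[2-hydroxy-4-methoxy-6-(2-oxopentyl)benzoyl]oxy}-6-propylbenzoic acid | CCCC(=O)Cc1cc(OC)cc(O)c1C(=O)Oc1cc(O)c(C(=O)O)c(CCC)c1 | target

**Step count and risks**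

Total step count: 15. Longest linear sequence: 12 steps (steps 4 to 15, from 5-propylresorcinol 7).

Steps most likely to fail:

1. Step 10 (the proposed new method). What may go wrong:
   - E1cB loss of the ring B phenoxide from the malonate enolate to give an acylketene.
   - O-arylation of that phenoxide by the aryne.
   - Protonation of the aryl anion before it closes onto the ester (plain alpha-arylation).
   - Cyclisation of the product enolate onto the activated aryl ester with expulsion of ring B.

   Fallback with known chemistry, setting out from 6 and 12 and coming back at 19. The aryne from 6 is inserted into symmetric dibenzyl malonate (CsF, MeCN, 80 °C), the established dialkyl malonate insertion, to give benzyl 2-[2-(benzyloxy)-2-oxoethyl]-4,6-dimethoxybenzoate F1. Hydrogenolysis (H2, Pd/C) gives 2-(carboxymethyl)-4,6-dimethoxybenzoic acid F2. Acid-catalysed esterification with allyl alcohol (cat. H2SO4, rt) reacts only at the unhindered aliphatic acid and gives 2-[2-(allyloxy)-2-oxoethyl]-4,6-dimethoxybenzoic acid F3. The hindered benzoic acid is then joined to phenol 12 by the trifluoroacetic anhydride depside esterification (toluene, rt) to give 3-(benzyloxy)-4-[(benzyloxy)carbonyl]-5-propylphenyl 2-[2-(allyloxy)-2-oxoethyl]-4,6-dimethoxybenzoate F4. Deallylation with Pd(PPh3)4 (zerovalent palladium) and morpholine returns acid 19, from which steps 12 to 15 follow unchanged.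

2. Step 14. What may go wrong: Lewis-acid-promoted enolisation of the 2-oxopentyl ketone and attack of the enol oxygen on the boron-activated depside carbonyl (isocoumarin formation with loss of ring B), and partial cleavage of the benzyl ester or of the C4 methyl ether on warming.

   Fallback that keeps the ketone away from the Lewis acid, setting out from 20 and coming back at 22. The thioester 20 is treated with BCl3 and pentamethylbenzene (CH2Cl2, −78 → 0 °C) to give benzyl 4-({2-[2-(ethylsulfanyl)-2-oxoethyl]-6-hydroxy-4-methoxybenzoyl}oxy)-2-hydroxy-6-propylbenzoate F5. The Fukuyama coupling is then run on this diphenol with an excess of n-PrZnBr and PdCl2(PPh3)2; palladium-catalysed coupling of alkylzinc halides is fast enough to tolerate hydrogen-bonded phenols. This gives 22, and step 15 follows.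

3. Step 4. What may go wrong: carboxylation at C2 between the two hydroxyl groups in place of C4, incomplete conversion, and decarboxylation of the acid during isolation.

   Fallback that builds the carboxyl carbon by formylation, setting out from 7 and coming back at 11. Vilsmeier–Haack formylation (POCl3, DMF, then aqueous hydrolysis) reliably attacks 5-alkylresorcinols para to one hydroxyl and gives 2,4-dihydroxy-6-propylbenzaldehyde F6. Selective silylation of the non-chelated hydroxyl (TBSCl, imidazole) gives 4-[(tert-butyldimethylsilyl)oxy]-2-hydroxy-6-propylbenzaldehyde F7. Mitsunobu benzylation (BnOH, PPh3, DIAD) gives 2-(benzyloxy)-4-[(tert-butyldimethylsilyl)oxy]-6-propylbenzaldehyde F8. Pinnick oxidation (NaClO2, NaH2PO4, 2-methyl-2-butene, t-BuOH/H2O) gives 2-(benzyloxy)-4-[(tert-butyldimethylsilyl)oxy]-6-propylbenzoic acid F9. Benzylation of the carboxylate (BnBr, KHCO3, DMF) gives 11, and the route continues at step 8.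

**Further compounds**

F1 | step 10 | benzyl 2-[2-(benzyloxy)-2-oxoethyl]-4,6-dimethoxybenzoate | COc1cc(OC)c(C(=O)OCc2ccccc2)c(CC(=O)OCc2ccccc2)c1
F2 | step 10 | 2-(carboxymethyl)-4,6-dimethoxybenzoic acid | COc1cc(OC)c(C(=O)O)c(CC(=O)O)c1
F3 | step 10 | 2-[2-(allyloxy)-2-oxoethyl]-4,6-dimethoxybenzoic acid | COc1cc(OC)c(C(=O)O)c(CC(=O)OCC=C)c1
F4 | step 10 | 3-(benzyloxy)-4-[(benzyloxy)carbonyl]-5-propylphenyl 2-[2-(allyloxy)-2-oxoethyl]-4,6-dimethoxybenzoate | COc1cc(OC)c(C(=O)Oc2cc(OCc3ccccc3)c(C(=O)OCc3ccccc3)c(CCC)c2)c(CC(=O)OCC=C)c1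
F5 | step 14 | benzyl 4-({2-[2-(ethylsulfanyl)-2-oxoethyl]-6-hydroxy-4-methoxybenzoyl}oxy)-2-hydroxy-6-propylbenzoate | CCSC(=O)Cc1cc(OC)cc(O)c1C(=O)Oc1cc(O)c(C(=O)OCc2ccccc2)c(CCC)c1
F6 | step 4 | 2,4-dihydroxy-6-propylbenzaldehyde | CCCc1cc(O)cc(O)c1C=O
F7 | step 4 | 4-[(tert-butyldimethylsilyl)oxy]-2-hydroxy-6-propylbenzaldehyde | CCCc1cc(O[Si](C)(C)C(C)(C)C)cc(O)c1C=O
F8 | step 4 | 2-(benzyloxy)-4-[(tert-butyldimethylsilyl)oxy]-6-propylbenzaldehyde | CCCc1cc(O[Si](C)(C)C(C)(C)C)cc(OCc2ccccc2)c1C=O
F9 | step 4 | 2-(benzyloxy)-4-[(tert-butyldimethylsilyl)oxy]-6-propylbenzoic acid | CCCc1cc(O[Si](C)(C)C(C)(C)C)cc(OCc2ccccc2)c1C(=O)O
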